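- Taken as loss of D, the reading at 3.00 min and the one at 15.0 min of the dusk run, which is this very flask followed so far, give 0.0199 min⁻¹ and 0.0201 min⁻¹, a first-order constant that stays steady across these two readings.
- That constant, a reading with its scatter, puts the time to halve the D in this flask at 34.5 min, and this half-life of D is what I carry.

| flask | D | J | Z | remark |
|---|---|---|---|---|
| dusk | 2 M | 2.4 M | 4 mM | the very flask that is asked about, followed so far |
| flask | 2.0 M | 2.40 M | 4.0 mM |  |

dusk run (percent of the D charged)

| time / min | E / % |
|---|---|
| 1.33 | 2.7 |
| 3.00 | 5.8 |
| 6.00 | 10.7 |
| 15.0 | 26.0 |

(scatter of a reading: 0.5 percentage points)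

- no earlier run changes the charge of Z; that part of a forecast is a guess
- no earlier run changes the charge of J; that part of a forecast is a guess

- apparent order in Z when 5.0% of the D are converted (percent change of the rate of making E for one percent more Z charged)
- apparent order in J when 5.0% of the D are converted (percent change of the rate of making E for one percent more J charged)

- My doubt is that J falls as well: if one J is spent per E, the dusk run is down 21.7% of its charge of J at 15.0 min.
- I try the opposite view, with the rate following J and ignoring D. The same two readings then give 0.0165 min⁻¹ and 0.0163 min⁻¹, just as steady, so the objection stands.
- My better statement is therefore a line, not a point: the order in D plus 0.833 times the order in J comes to about one. If the order in D lies between zero and one, my estimate of the order in J runs from zero to roughly 1.20, and since neither J nor Z was varied, first order in Z is a plain guess of mine.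
- The forecast commits further, with 0.9 in Z and 0.5 in J, while granting that “this single run cannot divide it between D and J”.

- The flask gives 0.82 in Z, which the forecast meets, and 0.27 in J, so the forecast stands 1.85 times too high there.

    J + X ⇌ Q (K = 0.920 M⁻¹, k = 0.230 M⁻¹ s⁻¹)
    Q → Z + E (k = 2.80 s⁻¹)
    2 Q ⇌ G, settled at all times (K = 9100 M⁻¹)
    D + Z → X (k = 0.200 M⁻¹ s⁻¹)

- At 27.0 min the step D + Z into X by itself gives D a half-life of 29 min, shorter than my read 34.5 min, and X is made 1.00 times as fast as it is used up, each step taken net. The forward rate of J + X into Q alone gives X a half-life of 2.0 s, far shorter, and Z is 40.6% of the catalyst when 5.0% of the D are converted.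

The data come from a simulation with constants of no real substance; scatter was added.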